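The target is a twofold-symmetric diarylmethane. Two inner resorcinol-type rings share one CH2, and in each ring the carbon next to the bridge-bearing carbon carries a 2-(guaiacyl)ethyl chain. Raising the bridge CH2 to C=O turns it into a directing group whose oxygen reaches exactly these two carbons (C6–H and C6'–H; the other ortho sites C2/C2' are blocked by oxygen). One two-directional, ruthenium-catalysed, ketone-directed C–H alkylation (Murai-type anti-Markovnikov hydroarylation) adds both C–H bonds of 2,2'-bis(benzyloxy)-4,4'-dimethoxybenzophenone across O-benzyl-4-vinylguaiacol. This forges both aryl–CH2 bonds without halide, organometal or by-product. Hydrogenolysis and phenol-assisted borane deoxygenation of the carbonyl finish the synthesis.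

Key step: step 2

Remark: the target has no stereocentre and no configurationally stable axis. It is achiral, so no step needs stereocontrol.

Step 1
Reactants: 1 2,2'-dihydroxy-4,4'-dimethoxybenzophenone (benzophenone-6, commercial UV absorber)
Product: 2 2,2'-bis(benzyloxy)-4,4'-dimethoxybenzophenone
Conditions: BnBr (2.5 equiv), K2CO3 (3 equiv), DMF, 60 °C
Reagents that add atoms: benzyl bromide, BrCc1ccccc1
Why: Williamson etherification, in which carbonate in DMF breaks the two chelated O–H···O=C hydrogen bonds and the phenoxides displace bromide (SN2), masking the phenols that would otherwise tie up ruthenium as O,O-chelates in step 2.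

Step 2
Reactants: 2 2,2'-bis(benzyloxy)-4,4'-dimethoxybenzophenone; 3 4-benzyloxy-3-methoxystyrene (O-benzyl-4-vinylguaiacol, commercial; 5 equiv, two are incorporated)
Product: 5 bis[2-(benzyloxy)-6-{2-[4-(benzyloxy)-3-methoxyphenyl]ethyl}-4-methoxyphenyl]methanone, via mono-alkylated ketone 4 (not isolated)
Conditions: [RuCl2(p-cymene)]2 (5 mol %), P(4-CF3C6H4)3 (15 mol %), HCO2Na (30 mol %), BHT (cat.), toluene, 140 °C, sealed tube, Ar
Reagents that add atoms: none
Why: The low-valent ruthenium hydride formed from the Ru(II) salt, formate and phosphine binds the ketone oxygen of 2 and inserts into the single ortho C6–H to give a five-membered aryl-ruthenium hydride chelate; styrene 3 then inserts into Ru–H with ruthenium on its terminal carbon, and C–C reductive elimination forms the aryl–CH2 bond of 4. The same carbonyl then turns into the plane of the second ring and repeats the cycle at C6'–H, joining 4 to a second molecule of 3 to give 5. The closest known reaction type is the Murai reaction, the carbonyl-directed Ru-catalysed ortho C–H alkylation of aromatic ketones, in its anti-Markovnikov styrene-hydroarylation variant. No ring is closed in the product and no stereocentre is formed. Site selectivity is secured by the substrate: each ring has only one ortho C–H, C2/C2' carry OBn, C3–H and C5–H lie outside the reach of the five-membered chelate, and over-alkylation is therefore impossible. Linear over branched addition should follow from reversible hydrometalation with product-determining reductive elimination of the less hindered primary alkyl, helped by the electron-poor phosphine, and excess 3 should drive the mono-adduct on to the bis-adduct.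

Step 3
Reactants: 5 bis[2-(benzyloxy)-6-{2-[4-(benzyloxy)-3-methoxyphenyl]ethyl}-4-methoxyphenyl]methanone
Product: 6 bis{2-hydroxy-6-[2-(4-hydroxy-3-methoxyphenyl)ethyl]-4-methoxyphenyl}methanone
Conditions: H2 (1 atm), 10 % Pd/C, EtOAc/MeOH, rt
Reagents that add atoms: none
Why: Heterogeneous hydrogenolysis of four aryl benzyl ethers, during which the tetra-ortho-substituted, hydrogen-bonded and electron-rich diaryl ketone should stay untouched at 1 atm, and any portion that is reduced would converge on 9 in step 4.

Step 4
Reactants: 6 bis{2-hydroxy-6-[2-(4-hydroxy-3-methoxyphenyl)ethyl]-4-methoxyphenyl}methanone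
Product: 9 2,2'-methylenebis{3-[2-(4-hydroxy-3-methoxyphenyl)ethyl]-5-methoxyphenol} (target), via benzhydrol 7 (not isolated), via ortho-quinone methide 8 (not isolated)
Conditions: BH3·THF (10 equiv), THF, 0 → 65 °C; then H2O, 1 M HCl work-up
Reagents that add atoms: none
Why: Borane deoxygenation of an electron-rich ortho-hydroxy diaryl ketone, in which the aryloxyborane formed at the flanking phenol chelates and activates the hindered C=O for the small hydride donor, the boron-bound benzhydrol 7 collapses (push from ortho-O and para-OMe) to ortho-quinone methide 8, and a further B–H reduces 8 to the CH2 bridge before the pendant guaiacyl ring can attack.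

Compound list
1 | 2,2'-dihydroxy-4,4'-dimethoxybenzophenone | COc1ccc(C(=O)c2ccc(OC)cc2O)c(O)c1 | starting material
2 | 2,2'-bis(benzyloxy)-4,4'-dimethoxybenzophenone | COc1ccc(C(=O)c2ccc(OC)cc2OCc2ccccc2)c(OCc2ccccc2)c1 | intermediate
3 | 4-benzyloxy-3-methoxystyrene | C=Cc1ccc(OCc2ccccc2)c(OC)c1 | starting material
4 | [2-(benzyloxy)-4-methoxyphenyl][2-(benzyloxy)-6-{2-[4-(benzyloxy)-3-methoxyphenyl]ethyl}-4-methoxyphenyl]methanone (mono-alkylated ketone, not isolated) | COc1ccc(C(=O)c2c(OCc3ccccc3)cc(OC)cc2CCc2ccc(OCc3ccccc3)c(OC)c2)c(OCc2ccccc2)c1 | intermediate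
5 | bis[2-(benzyloxy)-6-{2-[4-(benzyloxy)-3-methoxyphenyl]ethyl}-4-methoxyphenyl]methanone | COc1cc(OCc2ccccc2)c(C(=O)c2c(OCc3ccccc3)cc(OC)cc2CCc2ccc(OCc3ccccc3)c(OC)c2)c(CCc2ccc(OCc3ccccc3)c(OC)c2)c1 | intermediate
6 | bis{2-hydroxy-6-[2-(4-hydroxy-3-methoxyphenyl)ethyl]-4-methoxyphenyl}methanone | COc1cc(O)c(C(=O)c2c(O)cc(OC)cc2CCc2ccc(O)c(OC)c2)c(CCc2ccc(O)c(OC)c2)c1 | intermediate
7 | bis{2-hydroxy-6-[2-(4-hydroxy-3-methoxyphenyl)ethyl]-4-methoxyphenyl}methanol (boron-bound in the flask, drawn free; not isolated) | COc1cc(O)c(C(O)c2c(O)cc(OC)cc2CCc2ccc(O)c(OC)c2)c(CCc2ccc(O)c(OC)c2)c1 | intermediate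
8 | 6-({2-hydroxy-6-[2-(4-hydroxy-3-methoxyphenyl)ethyl]-4-methoxyphenyl}methylidene)-5-[2-(4-hydroxy-3-methoxyphenyl)ethyl]-3-methoxycyclohexa-2,4-dien-1-one (ortho-quinone methide, phenols boron-bound in the flask, drawn free; not isolated) | COC1=CC(=O)C(=Cc2c(O)cc(OC)cc2CCc2ccc(O)c(OC)c2)C(CCc2ccc(O)c(OC)c2)=C1 | intermediate
9 | 2,2'-methylenebis{3-[2-(4-hydroxy-3-methoxyphenyl)ethyl]-5-methoxyphenol} | COc1cc(O)c(Cc2c(O)cc(OC)cc2CCc2ccc(O)c(OC)c2)c(CCc2ccc(O)c(OC)c2)c1 | target

Total step count: 4
Longest linear sequence: 4 steps (1 → 2 → 5 → 6 → 9)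

Steps most likely to fail

Step 2. Several processes could go wrong:
- The second C–H insertion may stall, because the carbonyl of the mono-adduct is twisted by three ortho substituents.
- Low-valent ruthenium may insert into the chelation-accessible ortho C–OBn bond.
- Branched insertion may compete with linear insertion.
- The electron-rich styrene may oligomerise thermally and be used up.

Fallback: replace hydroarylation by a redox-different C–H reaction. It sets out from 2 and 3. Ru(II)-catalysed ketone-directed oxidative (dehydrogenative Heck-type) ortho-alkenylation uses [RuCl2(p-cymene)]2, AgSbF6 and Cu(OAc)2 in 1,2-dichloroethane at 110 °C. It avoids Ru(0), and β-hydride elimination fixes the linear regiochemistry. It should give the bis-stilbene ketone bis[2-(benzyloxy)-6-{(E)-2-[4-(benzyloxy)-3-methoxyphenyl]ethenyl}-4-methoxyphenyl]methanone F1. Hydrogenation of F1 over Pd/C saturates both alkenes while the four benzyl ethers are cleaved, and the route is rejoined at 6.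

Step 4. Hydride delivery to the tetra-ortho-substituted carbonyl may be slow. Ionisation at the bridge carbon may also be followed by intramolecular Friedel–Crafts closure of a seven-membered ring onto the guaiacyl ring before hydride capture.

Fallback: change the order of deoxygenation and deprotection. It sets out from 5. LiAlH4 in refluxing THF reduces the hindered ketone to the tetra-O-benzyl benzhydrol bis[2-(benzyloxy)-6-{2-[4-(benzyloxy)-3-methoxyphenyl]ethyl}-4-methoxyphenyl]methanol F2. One hydrogenolysis (H2, Pd/C, EtOAc/EtOH, trace AcOH) then removes the doubly benzylic hydroxyl together with all four benzyl ethers on the catalyst surface, and the route is rejoined at 9.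

Step 3. Hydrogenolysis of the two benzyl ethers buried next to the carbonyl may be incomplete. Phosphine or ruthenium residues carried over from step 2 may poison the palladium.

Fallback: switch from surface hydrogenolysis to Lewis-acid ether cleavage. It sets out from 5. BCl3 with pentamethylbenzene as benzyl-cation scavenger in CH2Cl2 at −78 °C should cleave the four benzyl ethers and leave the aryl methyl ethers in place, since none of them flanks the carbonyl. The route is rejoined at 6. This detour makes no compound outside the list (F0).

Further compounds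
F1 | step 2 | bis[2-(benzyloxy)-6-{(E)-2-[4-(benzyloxy)-3-methoxyphenyl]ethenyl}-4-methoxyphenyl]methanone | COc1cc(OCc2ccccc2)c(C(=O)c2c(OCc3ccccc3)cc(OC)cc2/C=C/c2ccc(OCc3ccccc3)c(OC)c2)c(/C=C/c2ccc(OCc3ccccc3)c(OC)c2)c1
F2 | step 4 | bis[2-(benzyloxy)-6-{2-[4-(benzyloxy)-3-methoxyphenyl]ethyl}-4-methoxyphenyl]methanol | COc1cc(OCc2ccccc2)c(C(O)c2c(OCc3ccccc3)cc(OC)cc2CCc2ccc(OCc3ccccc3)c(OC)c2)c(CCc2ccc(OCc3ccccc3)c(OC)c2)c1
F0 | step 3 | none | none
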